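Ring A is disconnected between the ketone carbon C3 and the gem-dimethyl carbon C4 (drimane numbering; C11 is the OCH2 carbon). This α-quaternary ketone is read as a nitrile plus the tertiary radical that hydrogen-atom transfer makes from an isopropenyl group, which turns ring B, with its C8 methyl, C7=C8 alkene and C5 side chain, into (S)-carvone. The key step, an iron-hydride-initiated 6-exo radical cyclization onto the nitrile, builds ring A, the C3 carbonyl and the C4 quaternary centre in one operation. Its precursor is a monocyclic cyclohexene bearing isopropenyl at C5, methyl and cis-2-cyanoethyl at C10, and hydroxymethyl at C9.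

Key step: step 6

Remark on the chemistry: the target as written is the cis-fused isomer, with H-5, the C10 methyl and H-9 on one face (β), so that the C4, C1 and C11 substituents are mutually cis (α) on ring B; every stereochemical argument below refers to this isomer.

Step 1
Reactants: 1 (S)-(+)-carvone
Product: 2 (5R,6Z)-6-(hydroxymethylidene)-2-methyl-5-(prop-1-en-2-yl)cyclohex-2-en-1-one
Conditions: NaH, HCO2Et, cat. EtOH, THF, 0 °C to rt; aq. HCl work-up
Reagents that add atoms: ethyl formate CCOC=O
Why: Claisen-type formylation at the α′ methylene is driven to completion by the chelated sodium enolate of the β-ketoaldehyde, whereas formylation at the methyl-bearing α carbon cannot be trapped in this way and reverts; the C5 stereocentre of carvone is not touched.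

Step 2
Reactants: 2 (5R,6Z)-6-(hydroxymethylidene)-2-methyl-5-(prop-1-en-2-yl)cyclohex-2-en-1-one; 3 acrylonitrile
Product: 5 3-[(6S)-3-methyl-2-oxo-6-(prop-1-en-2-yl)cyclohex-3-en-1-yl]propanenitrile, via formyl Michael adduct 4 (not isolated)
Conditions: Et3N (cat.), MeCN, 40 °C; then K2CO3 (cat.), MeOH, rt
Reagents that add atoms: none
Why: The doubly stabilised enolate of 2 should undergo clean mono-Michael addition (the α-cyano carbanion is protonated at once by the acidic ketoaldehyde and so cannot attack the enone), and the now non-enolisable formyl group is then removed by methoxide in a retro-Claisen cleavage, leaving the α′ centre as an inconsequential mixture of epimers.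

Step 3
Reactants: 5 3-[(6S)-3-methyl-2-oxo-6-(prop-1-en-2-yl)cyclohex-3-en-1-yl]propanenitrile
Product: 6 3-[(1S,6R)-1,3-dimethyl-2-oxo-6-(prop-1-en-2-yl)cyclohex-3-en-1-yl]propanenitrile
Conditions: LiN(SiMe3)2, THF, −78 to −40 °C; then MeI, −78 to 0 °C
Reagents that add atoms: iodomethane CI
Why: LiN(SiMe3)2 deprotonates the α′ methine of the ketone but is too weak a base for the alkyl nitrile, and the cross-conjugated enolate is methylated on the face opposite the neighbouring isopropenyl group (enolate alkylation under 1,2-induction), which sets the C10 quaternary centre with methyl trans and cyanoethyl cis to isopropenyl.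

Step 4
Reactants: 6 3-[(1S,6R)-1,3-dimethyl-2-oxo-6-(prop-1-en-2-yl)cyclohex-3-en-1-yl]propanenitrile
Product: 7 3-[(3R,7R,8S)-4,8-dimethyl-7-(prop-1-en-2-yl)-1-oxaspiro[2.5]oct-4-en-8-yl]propanenitrile
Conditions: Me3S+ I−, KN(SiMe3)2, THF, −10 °C; then 6, −10 °C to rt
Reagents that add atoms: trimethylsulfonium iodide C[S+](C)C.[I-]
Why: Corey–Chaykovsky epoxidation, in which the unstabilised sulfonium ylide adds irreversibly in 1,2-fashion to the enone carbonyl from the β face (the face that carries only the C10 methyl and lies opposite the isopropenyl and cyanoethyl groups), so that the new CH2 is β and the epoxide oxygen α at C9.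

Step 5
Reactants: 7 3-[(3R,7R,8S)-4,8-dimethyl-7-(prop-1-en-2-yl)-1-oxaspiro[2.5]oct-4-en-8-yl]propanenitrile
Product: 8 3-[(1S,2R,6R)-2-(hydroxymethyl)-1,3-dimethyl-6-(prop-1-en-2-yl)cyclohex-3-en-1-yl]propanenitrile
Conditions: Pd2(dba)3·CHCl3 (cat.), n-Bu3P, HCO2H, Et3N, 1,4-dioxane, rt to 40 °C
Reagents that add atoms: none
Why: Palladium-catalysed formate hydrogenolysis of an alkenyl oxirane, in which zerovalent palladium ionises the allylic C–O bond anti to oxygen and the formate-derived hydride passes from the metal to the more substituted allyl terminus C9, so that net inversion places H-9 β and the hydroxymethyl group α (cis to the cyanoethyl chain) while the C7=C8 alkene stays in place.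

Step 6
Reactants: 8 3-[(1S,2R,6R)-2-(hydroxymethyl)-1,3-dimethyl-6-(prop-1-en-2-yl)cyclohex-3-en-1-yl]propanenitrile
Product: 10 (4aS,5R,8aS)-5-(hydroxymethyl)-1,1,4a,6-tetramethyl-3,4,4a,5,8,8a-hexahydronaphthalen-2(1H)-one, via bicyclic ketimine 9 (not isolated)
Conditions: Fe(acac)3 (30 mol %), PhSiH3, degassed EtOH (0.02 M), 60 °C; then 1 M aq. HCl, THF, rt
Reagents that add atoms: water O
Why: A trivalent iron hydride formed from Fe(acac)3 and PhSiH3 in ethanol transfers a hydrogen atom to the terminal CH2 of the isopropenyl group, the tertiary C4 radical adds to the nitrile carbon, and the iminyl radical is reduced and protonated by divalent iron and ethanol to the NH ketimine 9, which aqueous acid hydrolyses to the ketone. The closest known reaction type is the hydrogen-atom-transfer-initiated reductive cyclization of alkenyl nitriles to α-quaternary cycloalkanones. Ring A closes in the 6-exo-dig mode. No stereocentre is created (C4 carries two methyls and C3 becomes trigonal); the cis ring fusion follows from the cis arrangement of the C5 and C10 arms fixed by carvone and step 3. The step needs hydrogen-atom transfer to the 1,1-disubstituted alkene rather than the more hindered trisubstituted ring alkene, and ring closure rather than reduction of the radical; the first is the normal preference of iron hydrides, the second is served by the low standing concentration of hydride, high dilution and the proximity of the two cis arms.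

Step 7
Reactants: 10 (4aS,5R,8aS)-5-(hydroxymethyl)-1,1,4a,6-tetramethyl-3,4,4a,5,8,8a-hexahydronaphthalen-2(1H)-one; 11 umbelliferone
Product: 12 7-{[(1R,4aS,8aS)-2,5,5,8a-tetramethyl-6-oxo-1,4,4a,5,6,7,8,8a-octahydronaphthalen-1-yl]methoxy}-2H-chromen-2-one
Conditions: PPh3, diisopropyl azodicarboxylate, THF, 0 °C to rt
Reagents that add atoms: none
Why: Mitsunobu etherification, in which the acidic 7-hydroxyl of umbelliferone displaces the alkoxyphosphonium ion of the primary alcohol at the CH2 carbon, a substitution that touches no stereocentre and leaves ketone, alkene and lactone unchanged.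

Compound list
1 | (S)-(+)-carvone, (5S)-2-methyl-5-(prop-1-en-2-yl)cyclohex-2-en-1-one | CC1=CC[C@H](C(C)=C)CC1=O | starting material
2 | (5R,6Z)-6-(hydroxymethylidene)-2-methyl-5-(prop-1-en-2-yl)cyclohex-2-en-1-one | CC1=CC[C@H](C(C)=C)/C(=C/O)C1=O | intermediate
3 | acrylonitrile | C=CC#N | starting material
4 | 3-[(1R,6R)-1-formyl-3-methyl-2-oxo-6-(prop-1-en-2-yl)cyclohex-3-en-1-yl]propanenitrile | CC1=CC[C@H](C(C)=C)[C@@](C=O)(CCC#N)C1=O | intermediate (not isolated)
5 | 3-[(6S)-3-methyl-2-oxo-6-(prop-1-en-2-yl)cyclohex-3-en-1-yl]propanenitrile (both C1 epimers) | CC1=CC[C@H](C(C)=C)C(CCC#N)C1=O | intermediate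
6 | 3-[(1S,6R)-1,3-dimethyl-2-oxo-6-(prop-1-en-2-yl)cyclohex-3-en-1-yl]propanenitrile | CC1=CC[C@H](C(C)=C)[C@@](CCC#N)(C)C1=O | intermediate
7 | 3-[(3R,7R,8S)-4,8-dimethyl-7-(prop-1-en-2-yl)-1-oxaspiro[2.5]oct-4-en-8-yl]propanenitrile | CC1=CC[C@H](C(C)=C)[C@@](CCC#N)(C)[C@@]12CO2 | intermediate
8 | 3-[(1S,2R,6R)-2-(hydroxymethyl)-1,3-dimethyl-6-(prop-1-en-2-yl)cyclohex-3-en-1-yl]propanenitrile | CC1=CC[C@H](C(C)=C)[C@@](CCC#N)(C)[C@@H]1CO | intermediate
9 | (4aS,5R,8aS)-5-(hydroxymethyl)-1,1,4a,6-tetramethyl-3,4,4a,5,8,8a-hexahydronaphthalen-2(1H)-imine | CC1=CC[C@@H]2C(C)(C)C(=N)CC[C@]2(C)[C@@H]1CO | intermediate (not isolated)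
10 | (4aS,5R,8aS)-5-(hydroxymethyl)-1,1,4a,6-tetramethyl-3,4,4a,5,8,8a-hexahydronaphthalen-2(1H)-one | CC1=CC[C@@H]2C(C)(C)C(=O)CC[C@]2(C)[C@@H]1CO | intermediate
11 | umbelliferone, 7-hydroxy-2H-chromen-2-one | Oc1ccc2ccc(=O)oc2c1 | starting material
12 | 7-{[(1R,4aS,8aS)-2,5,5,8a-tetramethyl-6-oxo-1,4,4a,5,6,7,8,8a-octahydronaphthalen-1-yl]methoxy}-2H-chromen-2-one | CC1=CC[C@@H]2C(C)(C)C(=O)CC[C@]2(C)[C@@H]1COc1ccc2ccc(=O)oc2c1 | target

Total step count: 7. Longest linear sequence: 7 steps, from (S)-carvone.

Steps most likely to fail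

Step 6 is the most exposed. The tertiary C4 radical may be reduced to an isopropyl group, may return a hydrogen atom to give the isopropylidene isomer, or may abstract H-11 through a six-membered transition state before it reaches the weakly electrophilic nitrile. The fallback sets out from 8 and exchanges the nitrile for an aldehyde, which captures alkyl radicals far faster. Reduction with i-Bu2AlH (CH2Cl2, −78 °C; aqueous HCl) should give 3-[(1S,2R,6R)-2-(hydroxymethyl)-1,3-dimethyl-6-(prop-1-en-2-yl)cyclohex-3-en-1-yl]propanal F1. The same Fe(acac)3/PhSiH3 conditions, now as a hydrogen-atom-transfer alkene–carbonyl radical cyclization, should close ring A to (4aS,5R,8aS)-5-(hydroxymethyl)-1,1,4a,6-tetramethyl-1,2,3,4,4a,5,8,8a-octahydronaphthalen-2-ol F2 (either carbinol epimer serves). Mitsunobu coupling with 11 at the primary hydroxyl should give 7-{[(1R,4aS,8aS)-6-hydroxy-2,5,5,8a-tetramethyl-1,4,4a,5,6,7,8,8a-octahydronaphthalen-1-yl]methoxy}-2H-chromen-2-one F3, and Dess–Martin periodinane oxidation of the secondary alcohol comes back to the route at 12.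

Step 4 may suffer from slow addition of the ylide to a carbonyl flanked by a quaternary carbon and a methyl-substituted alkene, from decay of the ylide, and from imperfect face selectivity on the flexible monocycle. The fallback sets out from 6 and moves the C9 homologation to the bicyclic stage, where ring A shields the α face. The conditions of step 6 applied to 6 should give, through (4aR,8aS)-6-imino-2,5,5,8a-tetramethyl-4a,5,6,7,8,8a-hexahydronaphthalen-1(4H)-one F4 (not isolated), the cis-fused (4aR,8aS)-2,5,5,8a-tetramethyl-4,4a,7,8-tetrahydronaphthalene-1,6(5H,8aH)-dione F5. Selective ketalisation of the saturated ketone (ethylene glycol, pyridinium tosylate, benzene, reflux) should give (4aR,8aS)-6,6-(ethane-1,2-diyldioxy)-2,5,5,8a-tetramethyl-4a,5,6,7,8,8a-hexahydronaphthalen-1(4H)-one F6. Wittig methylenation (Ph3P=CH2 from the phosphonium bromide and KOC(CH3)3, toluene, 80 °C) should give (4aS,8aS)-6,6-(ethane-1,2-diyldioxy)-2,5,5,8a-tetramethyl-1-methylidene-1,4,4a,5,6,7,8,8a-octahydronaphthalene F7. Hydroboration of the exocyclic terminus of the diene with 9-borabicyclo[3.3.1]nonane from the face opposite ring A, then NaBO3, should give [(1R,4aS,8aS)-6,6-(ethane-1,2-diyldioxy)-2,5,5,8a-tetramethyl-1,4,4a,5,6,7,8,8a-octahydronaphthalen-1-yl]methanol F8. Aqueous HCl in THF removes the ketal and comes back to the route at 10.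

Step 5 may deliver the hydride to the C7 terminus (giving the isomer with a tetrasubstituted alkene), may lose a β-hydrogen from the allyl complex, or may isomerise the oxirane to an unsaturated aldehyde. The fallback sets out from 6 and brings in C11 at the aldehyde level, with H-9 set by protonation instead of hydride transfer. Wittig reaction with Ph3P=CHOCH3 (from the phosphonium chloride and KN(SiMe3)2, THF, 0 °C to rt) should give 3-[(1S,6R)-2-(methoxymethylidene)-1,3-dimethyl-6-(prop-1-en-2-yl)cyclohex-3-en-1-yl]propanenitrile F9. Mild hydrolysis (oxalic acid, wet THF, 0 °C) with kinetic protonation at C9 from the β face should give 3-[(1S,2R,6R)-2-formyl-1,3-dimethyl-6-(prop-1-en-2-yl)cyclohex-3-en-1-yl]propanenitrile F10. Immediate reduction with NaBH4 (MeOH, 0 °C) comes back to the route at 8.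

Further compounds
F1 | step 6 | 3-[(1S,2R,6R)-2-(hydroxymethyl)-1,3-dimethyl-6-(prop-1-en-2-yl)cyclohex-3-en-1-yl]propanal | CC1=CC[C@H](C(C)=C)[C@@](CCC=O)(C)[C@@H]1CO
F2 | step 6 | (4aS,5R,8aS)-5-(hydroxymethyl)-1,1,4a,6-tetramethyl-1,2,3,4,4a,5,8,8a-octahydronaphthalen-2-ol | CC1=CC[C@@H]2C(C)(C)C(O)CC[C@]2(C)[C@@H]1CO
F3 | step 6 | 7-{[(1R,4aS,8aS)-6-hydroxy-2,5,5,8a-tetramethyl-1,4,4a,5,6,7,8,8a-octahydronaphthalen-1-yl]methoxy}-2H-chromen-2-one | CC1=CC[C@@H]2C(C)(C)C(O)CC[C@]2(C)[C@@H]1COc1ccc2ccc(=O)oc2c1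
F4 | step 4 | (4aR,8aS)-6-imino-2,5,5,8a-tetramethyl-4a,5,6,7,8,8a-hexahydronaphthalen-1(4H)-one | CC1=CC[C@@H]2C(C)(C)C(=N)CC[C@]2(C)C1=O
F5 | step 4 | (4aR,8aS)-2,5,5,8a-tetramethyl-4,4a,7,8-tetrahydronaphthalene-1,6(5H,8aH)-dione | CC1=CC[C@@H]2C(C)(C)C(=O)CC[C@]2(C)C1=O
F6 | step 4 | (4aR,8aS)-6,6-(ethane-1,2-diyldioxy)-2,5,5,8a-tetramethyl-4a,5,6,7,8,8a-hexahydronaphthalen-1(4H)-one | CC1=CC[C@@H]2C(C)(C)C3(OCCO3)CC[C@]2(C)C1=O
F7 | step 4 | (4aS,8aS)-6,6-(ethane-1,2-diyldioxy)-2,5,5,8a-tetramethyl-1-methylidene-1,4,4a,5,6,7,8,8a-octahydronaphthalene | CC1=CC[C@@H]2C(C)(C)C3(OCCO3)CC[C@]2(C)C1=C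
F8 | step 4 | [(1R,4aS,8aS)-6,6-(ethane-1,2-diyldioxy)-2,5,5,8a-tetramethyl-1,4,4a,5,6,7,8,8a-octahydronaphthalen-1-yl]methanol | CC1=CC[C@@H]2C(C)(C)C3(OCCO3)CC[C@]2(C)[C@@H]1CO
F9 | step 5 | 3-[(1S,6R)-2-(methoxymethylidene)-1,3-dimethyl-6-(prop-1-en-2-yl)cyclohex-3-en-1-yl]propanenitrile | CC1=CC[C@H](C(C)=C)[C@@](CCC#N)(C)C1=COC
F10 | step 5 | 3-[(1S,2R,6R)-2-formyl-1,3-dimethyl-6-(prop-1-en-2-yl)cyclohex-3-en-1-yl]propanenitrile | CC1=CC[C@H](C(C)=C)[C@@](CCC#N)(C)[C@@H]1C=O
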